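**Retrosynthetic overview**
1. The target comes from a silyl-protected C40 bis-enyne by fluoride deprotection. Both triple bonds (C7≡C8 and C7'≡C8') are cut through the middle, giving C10 + C20 + C10.
2. Each sp–sp bond is made from ring–CH(Li)SO2Ph and a CHO of all-E crocetindial. C7/C7' (the former CHO carbon of safranal) and C8/C8' are all natural acceptor carbons. The sulfone turns the ring carbon into a donor and then leaves, which gives the alkyne. All seven chain C=C bonds are bought as E and none is made.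
3. Order of events: the ring A sulfone adds once to the dialdehyde, the ring B sulfone (as O,C-dianion) adds to the remaining CHO, and one KOt-Bu treatment performs all four eliminations.
4. Both sulfones come from safranyl phenyl sulfone. Brown hydroboration sets C3 (R), which is also C3' (called S only because of CIP ranking). C4' is set by allylic oxidation followed by hindered-hydride reduction, cis to the 3'-silyloxy group.
5. No ring is formed in the route. Both cyclohexene rings are carried in from safranal.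

Assumption: safranal and all-E crocetindial (8,8'-diapocarotene-8,8'-dial) are bought. Carotenoid numbering is used, with primes for the ring B half. The adduct centres C7/C8 and C7'/C8' are diastereomer mixtures and are drawn without configuration because step 8 destroys them. All polyene work is done under Ar in dim light.

Step 1
Reactants: 1 safranal (2,6,6-trimethylcyclohexa-1,3-diene-1-carbaldehyde)
Product: 2 safranol [(2,6,6-trimethylcyclohexa-1,3-dien-1-yl)methanol]
Conditions: NaBH4, MeOH, 0 °C
Reagents that add atoms: none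
Why: This is a borohydride 1,2-reduction of a hindered, fully substituted dienal, and no stereocentre is formed.

Step 2
Reactants: 2 safranol
Product: 4 safranyl phenyl sulfone {[(2,6,6-trimethylcyclohexa-1,3-dien-1-yl)methyl]sulfonyl}benzene, via safranyl bromide 3 (not isolated)
Conditions: PBr3, pyridine (cat.), Et2O, −20 °C; then PhSO2Na, DMF, 0 → 23 °C
Reagents that add atoms: sodium benzenesulfinate [Na+].[O-]S(=O)c1ccccc1; phosphorus tribromide BrP(Br)Br (bromine of 3 only)
Why: Bromination of the primary allylic alcohol is followed by SN2 S-alkylation of the soft sulfinate at the primary carbon, as used for β-cyclogeranyl sulfones, and the crude bromide is used cold to avoid allylic scrambling.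

Step 3
Reactants: 4 safranyl phenyl sulfone
Product: 6 (1R)-3,5,5-trimethyl-4-[(phenylsulfonyl)methyl]cyclohex-3-en-1-ol (3R in carotenoid numbering), via trialkylborane 5 (not isolated)
Conditions: (−)-α-pinene, BH3·SMe2, THF, 0 °C [gives (+)-Ipc2BH]; 4, −25 → 0 °C, 48 h; then 3 M NaOH, 30% H2O2, 0 → 23 °C
Reagents that add atoms: hydrogen peroxide OO; (+)-diisopinocampheylborane C[C@@H]1[C@@H](B[C@H]3C[C@H]4C[C@@H]([C@@H]3C)C4(C)C)C[C@H]2C[C@@H]1C2(C)C (boron and Ipc groups of 5 only)
Why: In this Brown asymmetric hydroboration–oxidation only the cis-disubstituted C3=C4 bond is accessible (C5=C6 is tetrasubstituted) and boron goes to C3, away from the C5 methyl; by Brown's cis-alkene model the (+)-α-pinene reagent that gives (R)-2-butanol from cis-2-butene maps onto 3S here, so the (−)-α-pinene reagent gives 3R, and the oxidation proceeds with retention.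

Step 4
Reactants: 6 (R)-hydroxy sulfone
Product: 7 fragment A, tert-butyl(dimethyl){[(1R)-3,5,5-trimethyl-4-[(phenylsulfonyl)methyl]cyclohex-3-en-1-yl]oxy}silane
Conditions: TBSCl, imidazole, DMF, 23 °C
Reagents that add atoms: tert-butyldimethylsilyl chloride CC(C)(C)[Si](C)(C)Cl
Why: This is a standard silylation of a secondary alcohol; the resulting ether withstands n-BuLi and KOt-Bu, is a poor leaving group and is removed by fluoride, and C3 is untouched.

Step 5
Reactants: 7 fragment A (the part not used in step 7)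
Product: 8 (6S)-6-[(tert-butyldimethylsilyl)oxy]-2,4,4-trimethyl-3-[(phenylsulfonyl)methyl]cyclohex-2-en-1-one
Conditions: Mn(OAc)3·2H2O (10 mol %), t-BuOOH (5 equiv, decane), 3 Å MS, EtOAc, 23 °C
Reagents that add atoms: tert-butyl hydroperoxide CC(C)(C)OO
Why: In this radical allylic C–H oxidation (Kharasch-type peroxidation then collapse to the enone), C4 is the only secondary allylic CH2, the C7 hydrogens are deactivated by the sulfone, and the neutral medium leaves the α-silyloxy centre unchanged (its label becomes S only by CIP ranking).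

Step 6
Reactants: 8 enone
Product: 9 fragment B, (1R,6S)-6-[(tert-butyldimethylsilyl)oxy]-2,4,4-trimethyl-3-[(phenylsulfonyl)methyl]cyclohex-2-en-1-ol (cis; 3S,4R in carotenoid numbering)
Conditions: LiBH(s-Bu)3, THF, −78 °C; then H2O
Reagents that add atoms: none
Why: This is a 1,2-reduction under steric approach control, because the β,β-disubstituted enone cannot take a conjugate hydride; the silyloxy group sits equatorial (an axial one would clash with the axial C1 methyl), so the bulky hydride enters along the equatorial trajectory and gives the pseudoaxial C4 alcohol cis to it (4R).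

Step 7
Reactants: 7 fragment A; 10 all-E crocetindial (2,6,11,15-tetramethylhexadeca-2,4,6,8,10,12,14-heptaenedial)
Product: 13 C30 β-benzoyloxy sulfone aldehyde (ring A–C7H(SO2Ph)–C8H(OBz)–hexaenal), via lithiated sulfone 11 (not isolated), via lithium aldolate 12 (not isolated)
Conditions: 7, n-BuLi (1.0 equiv), THF, −78 °C; cannulate into 10 (2.5 equiv, 0.01 M in THF), −78 °C; BzCl, −78 → −20 °C; excess 10 removed by trituration (Et2O/hexane) and reused
Reagents that add atoms: benzoyl chloride O=C(Cl)c1ccccc1; n-butyllithium [Li]CCCC (lithium of 11 and 12 only)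
Why: This Julia-type aldol addition of an α-sulfonyl carbanion joins two natural acceptor carbons (C7 began as the carbonyl carbon of safranal and C8 is a carbonyl carbon) only because the sulfone has made C7 a donor; the through-conjugated dialdehyde is more electrophilic than the alkoxide-bearing hexaenal formed from it, which together with the excess favours mono-addition, cold benzoylation stops retro-addition, and the two new centres are erased in step 8.

Step 8
Reactants: 9 fragment B; 13 C30 β-benzoyloxy sulfone aldehyde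
Product: 18 (3R,3'S,4'R)-3,3'-bis[(tert-butyldimethylsilyl)oxy]-4'-[(trimethylsilyl)oxy]-7,8,7',8'-tetradehydro-β,β-carotene (all-E), via dilithio sulfone 14 (not isolated), via dilithium dialkoxide 15 (not isolated), via silylated bis-sulfone 16 (not isolated), via bis(vinyl sulfone) 17 (not isolated)
Conditions: 9, n-BuLi (2.05 equiv), THF, −78 °C; 13 (1.1 equiv), −78 °C; Me3SiCl (2.5 equiv), −78 → −30 °C; KOt-Bu (10 equiv), THF, −30 → 23 °C, Ar, dark
Reagents that add atoms: chlorotrimethylsilane C[Si](C)(C)Cl; n-butyllithium [Li]CCCC (lithium of 14 and 15 only)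
Why: A second sulfone aldol addition is followed by the Otera–Orita double elimination (E1cB loss of benzoate or trimethylsilanolate to the vinyl sulfones, then loss of benzenesulfinate), so each lithiated sulfone serves as a ring–C≡ anion equivalent; keeping O-4' as its lithium alkoxide during the carbanion stage blocks vinylogous β-elimination because oxide cannot leave, neither vinyl sulfone has an adjacent sp3 C–H so the alkyne is the only 1,2-elimination outlet, no C=C is made or broken so the all-E chain of 10 is kept, and C3, C3' and C4' are not touched.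

Step 9
Reactants: 18 silyl-protected bis-enyne
Product: 19 target, (3S,4R,3'R)-7,8,7',8'-tetradehydro-β,β-carotene-3,4,3'-triol (all-E)
Conditions: Bu4NF, AcOH, THF, 0 → 23 °C, dark; crystallisation or HPLC removes any 9Z/9'Z isomer
Reagents that add atoms: none
Why: Buffered fluoride desilylation removes all three silyl ethers without acid, so the ionisable allylic C4–OH is neither epimerised nor eliminated.

**Compound list**
1 | safranal | CC1=C(C=O)C(C)(C)CC=C1 | starting material
2 | safranol | CC1=C(CO)C(C)(C)CC=C1 | intermediate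
3 | safranyl bromide | CC1=C(CBr)C(C)(C)CC=C1 | intermediate
4 | safranyl phenyl sulfone | CC1=C(CS(=O)(=O)c2ccccc2)C(C)(C)CC=C1 | intermediate
5 | (3R)-3-[bis(isopinocampheyl)boryl] sulfone (trialkylborane) | CC1=C(CS(=O)(=O)c2ccccc2)C(C)(C)C[C@H](B([C@H]3C[C@H]4C[C@@H]([C@@H]3C)C4(C)C)[C@H]5C[C@H]6C[C@@H]([C@@H]5C)C6(C)C)C1 | intermediate
6 | (1R)-3,5,5-trimethyl-4-[(phenylsulfonyl)methyl]cyclohex-3-en-1-ol | CC1=C(CS(=O)(=O)c2ccccc2)C(C)(C)C[C@H](O)C1 | intermediate
7 | fragment A, TBS ether of 6 | CC1=C(CS(=O)(=O)c2ccccc2)C(C)(C)C[C@H](O[Si](C)(C)C(C)(C)C)C1 | intermediate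
8 | (6S)-6-(TBSO)-2,4,4-trimethyl-3-[(phenylsulfonyl)methyl]cyclohex-2-en-1-one | O=S(=O)(c1ccccc1)CC2=C(C)C(=O)[C@@H](O[Si](C)(C)C(C)(C)C)CC2(C)C | intermediate
9 | fragment B, (1R,6S)-6-(TBSO)-2,4,4-trimethyl-3-[(phenylsulfonyl)methyl]cyclohex-2-en-1-ol | O=S(=O)(c1ccccc1)CC2=C(C)[C@@H](O)[C@@H](O[Si](C)(C)C(C)(C)C)CC2(C)C | intermediate
10 | all-E crocetindial | O=C/C(C)=C/C=C/C(C)=C/C=C/C=C(C)/C=C/C=C(\C)C=O | starting material
11 | C7-lithiated 7 | CC1=C(C([Li])S(=O)(=O)c2ccccc2)C(C)(C)C[C@H](O[Si](C)(C)C(C)(C)C)C1 | intermediate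
12 | lithium aldolate of 11 and 10 | CC1=C(C(S(=O)(=O)c2ccccc2)C(O[Li])/C(C)=C/C=C/C(C)=C/C=C/C=C(C)/C=C/C=C(\C)C=O)C(C)(C)C[C@H](O[Si](C)(C)C(C)(C)C)C1 | intermediate
13 | C30 β-benzoyloxy sulfone aldehyde | CC1=C(C(S(=O)(=O)c2ccccc2)C(OC(=O)c2ccccc2)/C(C)=C/C=C/C(C)=C/C=C/C=C(C)/C=C/C=C(\C)C=O)C(C)(C)C[C@H](O[Si](C)(C)C(C)(C)C)C1 | intermediate
14 | O-4,C-7-dilithio 9 | [Li]C(S(=O)(=O)c1ccccc1)C2=C(C)[C@@H](O[Li])[C@@H](O[Si](C)(C)C(C)(C)C)CC2(C)C | intermediate
15 | C40 dilithium dialkoxide (O-8', O-4') | CC1=C(C(S(=O)(=O)c2ccccc2)C(OC(=O)c2ccccc2)/C(C)=C/C=C/C(C)=C/C=C/C=C(C)/C=C/C=C(\C)C(O[Li])C(S(=O)(=O)c2ccccc2)C2=C(C)[C@@H](O[Li])[C@@H](O[Si](C)(C)C(C)(C)C)CC2(C)C)C(C)(C)C[C@H](O[Si](C)(C)C(C)(C)C)C1 | intermediate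
16 | C40 bis-sulfone, 8-OBz, 8'-OTMS, 4'-OTMS | CC1=C(C(S(=O)(=O)c2ccccc2)C(OC(=O)c2ccccc2)/C(C)=C/C=C/C(C)=C/C=C/C=C(C)/C=C/C=C(\C)C(O[Si](C)(C)C)C(S(=O)(=O)c2ccccc2)C2=C(C)[C@@H](O[Si](C)(C)C)[C@@H](O[Si](C)(C)C(C)(C)C)CC2(C)C)C(C)(C)C[C@H](O[Si](C)(C)C(C)(C)C)C1 | intermediate
17 | C40 7,7'-bis(vinyl sulfone) | CC1=C(C(S(=O)(=O)c2ccccc2)=C/C(C)=C/C=C/C(C)=C/C=C/C=C(C)/C=C/C=C(\C)C=C(S(=O)(=O)c2ccccc2)C2=C(C)[C@@H](O[Si](C)(C)C)[C@@H](O[Si](C)(C)C(C)(C)C)CC2(C)C)C(C)(C)C[C@H](O[Si](C)(C)C(C)(C)C)C1 | intermediate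
18 | 3,3'-bis-O-TBS-4'-O-TMS ether of the target | CC1=C(C#C/C(C)=C/C=C/C(C)=C/C=C/C=C(C)/C=C/C=C(\C)C#CC2=C(C)[C@@H](O[Si](C)(C)C)[C@@H](O[Si](C)(C)C(C)(C)C)CC2(C)C)C(C)(C)C[C@H](O[Si](C)(C)C(C)(C)C)C1 | intermediate
19 | (3S,4R,3'R)-7,8,7',8'-tetradehydro-β,β-carotene-3,4,3'-triol | CC1=C(C#C/C(C)=C/C=C/C(C)=C/C=C/C=C(C)/C=C/C=C(\C)C#CC2=C(C)[C@@H](O)[C@@H](O)CC2(C)C)C(C)(C)C[C@H](O)C1 | target

**Totals**
Total step count: 9. Longest linear sequence: 8 (steps 1, 2, 3, 4, 5, 6, 8, 9).

**Steps most likely to fail, with fallbacks**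

Step 8 carries the most risk.
- A hindered dianion must add to a conjugated aldehyde before retro-addition or proton transfer to the benzoyloxy sulfone terminus occurs.
- Four eliminations must then run cleanly on a heptaene.
- 1,4-Loss of sulfinate through the C5-methyl or C4 hydrogens, giving vinylallenes, is the likely side path.

The fallback sets out from 13 and comes back at 18. It builds the two triple bonds one after the other on a masked aldehyde instead of both at once. HC(OMe)3/PPTS in MeOH–CH2Cl2 converts 13 into its dimethyl acetal F1. With no carbonyl left, KOt-Bu takes only the ring A terminus through the double elimination to the enyne acetal F2. PPTS in wet acetone unmasks the C30 enyne aldehyde F3, which can be purified and checked for geometry. Dianion 14 is then added to F3 and the alkoxides are capped with Me3SiCl to give the silylated adduct F4. Only two eliminations with KOt-Bu then remain to reach 18.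

Step 7 is the second risk. Crocetindial is poorly soluble at −78 °C, so the soluble mono-adduct may compete for the carbanion and give the bis-adduct, which wastes the chiral fragment. The fallback sets out from 10 and comes back at 13. It desymmetrises the cheap C20 unit first. One equivalent of HC(OMe)3 with p-TsOH gives, after chromatography, crocetindial mono(dimethyl acetal) F5, and the recovered dialdehyde and bis-acetal are re-equilibrated. Carbanion 11 then has a single CHO to attack, the BzCl trap gives the dimethyl acetal F1, and PPTS in wet acetone releases 13.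

Step 5 is the third risk. The C4 hydrogens lie next to the silyloxy-bearing carbon, and oxidation of the C5 methyl or low conversion may compete. The fallback sets out from 4 and comes back at 9. It puts both oxygens on the diene instead of oxidising a C–H bond.
- Jacobsen–Katsuki epoxidation uses (R,R)-N,N'-bis(3,5-di-tert-butylsalicylidene)-1,2-cyclohexanediaminomanganese chloride (trivalent manganese), NaOCl and 4-phenylpyridine N-oxide in CH2Cl2 at 0 °C. It gives the (3S,4R)-epoxide F6. The sense of induction is taken from the analogy with indene, with the conjugated cis-alkene playing the same role.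
- Bu4NBr-catalysed CO2 insertion opens and recloses at allylic C4 with double inversion, so the net result is retention. It gives the cis cyclic carbonate F7.
- K2CO3/MeOH gives the cis-diol F8.
- TBSCl/imidazole silylates the less hindered homoallylic 3-OH to give 9.

**Further compounds**
F1 | step 8 | dimethyl acetal of 13 | CC1=C(C(S(=O)(=O)c2ccccc2)C(OC(=O)c2ccccc2)/C(C)=C/C=C/C(C)=C/C=C/C=C(C)/C=C/C=C(\C)C(OC)OC)C(C)(C)C[C@H](O[Si](C)(C)C(C)(C)C)C1
F2 | step 8 | (3R)-3-(TBSO)-7,8-didehydro-8'-apo-β-caroten-8'-al dimethyl acetal | CC1=C(C#C/C(C)=C/C=C/C(C)=C/C=C/C=C(C)/C=C/C=C(\C)C(OC)OC)C(C)(C)C[C@H](O[Si](C)(C)C(C)(C)C)C1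
F3 | step 8 | (3R)-3-(TBSO)-7,8-didehydro-8'-apo-β-caroten-8'-al | CC1=C(C#C/C(C)=C/C=C/C(C)=C/C=C/C=C(C)/C=C/C=C(\C)C=O)C(C)(C)C[C@H](O[Si](C)(C)C(C)(C)C)C1
F4 | step 8 | silylated adduct of 14 to F3 (8'-OTMS, 4'-OTMS, 7'-sulfone) | CC1=C(C#C/C(C)=C/C=C/C(C)=C/C=C/C=C(C)/C=C/C=C(\C)C(O[Si](C)(C)C)C(S(=O)(=O)c2ccccc2)C2=C(C)[C@@H](O[Si](C)(C)C)[C@@H](O[Si](C)(C)C(C)(C)C)CC2(C)C)C(C)(C)C[C@H](O[Si](C)(C)C(C)(C)C)C1
F5 | step 7 | crocetindial mono(dimethyl acetal) | O=C/C(C)=C/C=C/C(C)=C/C=C/C=C(C)/C=C/C=C(\C)C(OC)OC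
F6 | step 5 | (3S,4R)-3,4-epoxide of 4 | O=S(=O)(c1ccccc1)CC2=C(C)[C@H]3O[C@H]3CC2(C)C
F7 | step 5 | cis-(3S,4R) cyclic carbonate | O=S(=O)(c1ccccc1)CC2=C(C)[C@H]3OC(=O)O[C@H]3CC2(C)C
F8 | step 5 | (3S,4R)-cis-diol sulfone | O=S(=O)(c1ccccc1)CC2=C(C)[C@@H](O)[C@@H](O)CC2(C)C
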